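The constants of the steps are hidden from you, so follow one molecule of starting material and ask where you would find it once the flask has gone flat. Each listed step turns one molecule into one other.

| flask | starting material | remark | time |
|---|---|---|---|
| beta | 1.4 M | run made earlier |  |
| epsilon | 2.2 M | run made earlier |  |
| flask | 1.0 M |  | 15 min |

| run | time / min | starting material / % | target / % |
|---|---|---|---|
| beta | 0.667 | 10.3 | 21.8 |
| beta | 1.00 | 8.7 | 17.5 |
| beta | 1.50 | 7.4 | 15.9 |
| beta | 2.50 | 6.0 | 16.2 |
| beta | 4.00 | 6.5 | 14.8 |
| beta | 6.00 | 7.0 | 15.2 |
| beta | 10.0 | 5.8 | 17.4 |
| epsilon | 0.500 | 12.6 | 22.7 |
| epsilon | 1.33 | 8.1 | 16.3 |
| epsilon | 2.50 | 7.1 | 15.9 |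
| epsilon | 4.00 | 7.5 | 16.1 |
| epsilon | 5.00 | 8.2 | 15.7 |
| epsilon | 8.00 | 6.7 | 14.0 |
| epsilon | 10.0 | 6.7 | 15.3 |

(scatter of a reading: 1 percentage point)

- steps thought possible: starting material <-> isomer of the product A; starting material <-> target; starting material <-> dormant form; target <-> isomer of the product B
- what has gone from starting material into another species counts as reacted, even if it can come back
- the reaction counts as stopped when no species that holds the starting material changes by six tenths of a point or more over the second half of the time

* the state of affairs at 15 min: stopped, and by what, or still going (it is still moving / all of the starting material has reacted / forward and back rates have come level)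
* conversion of starting material at 15 min
* amount of target at 15 min, in percent of the starting material charged

From 2.50 min on, both runs stay flat within the scatter, and this flask gets 6.00 times that long, so I expect it to stop with forward and back rates level, which is thermodynamic control in the usual term. Conversion is then one minus the fraction still present as starting material.

A crude bracket for that fraction comes from the late readings: the highest, 8.2 %, makes its upper edge and the lowest, 5.8 %, its lower edge, each with the scatter of a reading. To tighten it, compare the late means. Beta gives 6.33 % and epsilon 7.24 %, a gap of 0.91 percentage points against a scatter of 0.67 points for such a gap, so these two runs do not clearly differ and I pool them, taking it as my assumption that the lower charge of this flask sits on the same plateau. That gives the rest share, the chance of finding a molecule as starting material on the plateau, 6.83 %. Two standard errors are 0.67 points, so I put conversion between 92.5 % and 93.8 %. The same pooling puts target between 15.0 % and 16.3 %.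

The forecast, forward and back rates have come level with 93.2 % conversion and 15.5 % target, sits inside both brackets and says “this is equilibrium rather than exhaustion”. The flask gives forward and back rates have come level, conversion 92.8 % and target 15.0 %.

    starting material ⇌ isomer of the product A (K = 3.10, k = 1.30 /s)
    starting material ⇌ target (K = 2.10, k = 3.30 /s)
    starting material ⇌ dormant form (K = 2.10, k = 0.0220 /s)
    target ⇌ isomer of the product B (K = 2.70, k = 0.0330 /s)

The flask's remaining 7.16 % of starting material lies inside the bracket on the rest share, and conversion and target lie inside theirs. Now take the same flask with 2.5 M of starting material, a charge above both runs. The rest share again predicts 93.2 % conversion, with the same bracket. That flask's conversion comes out at 92.8 %, with 7.16 % of its charge left as starting material and 15.0 % as target.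

The numbers in the tables are simulated with made-up constants; scatter was added.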